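**Retrosynthetic overview**

1. Helenien is all-E (3R,3'R,6'R)-lutein dipalmitate. The palmitates go on last, and the C40 polyene is cut at C11=C12 and C11'=C12' into β-C15 phosphonium salt 24, C10 dialdehyde 25 and ε-C15 phosphonium salt 14 (two Wittig reactions).
2. The strategy rests on the ε ring (C1'–C6'): its C1'–C6' bond links the gem-dimethyl carbon C1' to the chain-bearing methine C6', the ring alkene is C4'=C5', and the C3' oxygen sits 1,4 to C6'. That bond is made by proton-initiated cation–olefin cyclisation of the acyclic isopropenyl dienone 11 to silylated 3-hydroxy-α-ionone 12, with the C3' carbinol relaying its configuration to C6'.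
3. Dienone 11 is built with the carbinol set first from (R)-epichlorohydrin (isopropenyl Grignard, then acetylide), followed by methylalumination/hydroxymethylation and oxidation–Wittig homologation, so that no hydride- or base-mediated C–C bond formation has to be run on the dienone.
4. Ring order: the β ring is bought in ketoisophorone 15 and only functionalised (actinol, enol triflate, Heck reaction); the ε ring is the only ring formed, in step 6.

Key step: step 6

Assumption: the tertiary carbinol carbons created in steps 7 and 14 are carried as both epimers because each is flattened in the next step, and the hindered Z isomers from the two Wittig couplings are taken to all-E by heating.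

**Step 1**
Reactants: 1 (R)-epichlorohydrin
Product: 2 (2R)-1-chloro-4-methylpent-4-en-2-ol
Conditions: CH2=C(CH3)MgBr (1.3 equiv), CuI (10 mol %), THF, −40 → −20 °C; aq NH4Cl
Reagents that add atoms: isopropenylmagnesium bromide, C=C(C)[Mg]Br
Why: Copper-catalysed Grignard opening of the epoxide at its unsubstituted carbon (SN2) does not touch the C–O stereocentre of 1, so 2 keeps the R configuration that becomes C3'.

**Step 2**
Reactants: 2 (2R)-1-chloro-4-methylpent-4-en-2-ol
Product: 4 (4R)-6-methylhept-6-en-1-yn-4-ol, via (2R)-2-(2-methylprop-2-en-1-yl)oxirane 3 (not isolated)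
Conditions: LiC≡CH·H2NCH2CH2NH2 (3 equiv), DMSO, 0 °C → rt; aq NH4Cl
Reagents that add atoms: lithium acetylide (ethylenediamine complex), [Li]C#C
Why: The acetylide first closes the chlorohydrin to epoxide 3 (intramolecular Williamson reaction) and then opens it at the CH2 terminus (SN2 epoxide alkynylation), so the carbinol carbon is never a reacting atom and stays R.

**Step 3**
Reactants: 4 (4R)-6-methylhept-6-en-1-yn-4-ol
Product: 5 tert-butyl{[(4R)-6-methylhept-6-en-1-yn-4-yl]oxy}diphenylsilane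
Conditions: TBDPSCl, imidazole, DMF, rt
Reagents that add atoms: tert-butyl(chloro)diphenylsilane, CC(C)(C)[Si](Cl)(c1ccccc1)c1ccccc1
Why: Standard silylation of a secondary alcohol, with the bulky and weakly basic tert-butyldiphenylsilyl ether chosen as the common silyl ether most resistant to Brønsted acid.

**Step 4**
Reactants: 5 tert-butyl{[(4R)-6-methylhept-6-en-1-yn-4-yl]oxy}diphenylsilane
Product: 8 (2E,5R)-5-{[tert-butyl(diphenyl)silyl]oxy}-3,7-dimethylocta-2,7-dien-1-ol, via E-alkenyl(dimethyl)alane 6 (not isolated), via lithium butyl(alkenyl)dimethylalanate 7 (not isolated)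
Conditions: AlMe3 (2.5 equiv), Cp2ZrCl2 (0.25 equiv), CH2Cl2, 0 °C → rt; volatiles removed; n-BuLi, THF, −78 → 0 °C; (CH2O)n, rt; aq KNaC4H4O6
Reagents that add atoms: trimethylaluminium, C[Al](C)C; paraformaldehyde (as formaldehyde), C=O
Why: Zirconium-catalysed syn-methylalumination of the terminal alkyne (Negishi carboalumination) puts CH3 on the internal carbon and Al on the terminus with E geometry, the alanate is hydroxymethylated with retention, and the 1,1-disubstituted alkene and the silyl ether are inert to AlMe3/Cp2ZrCl2.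

**Step 5**
Reactants: 8 (2E,5R)-5-{[tert-butyl(diphenyl)silyl]oxy}-3,7-dimethylocta-2,7-dien-1-ol; 9 1-(triphenylphosphoranylidene)propan-2-one
Product: 11 (3E,5E,8R)-8-{[tert-butyl(diphenyl)silyl]oxy}-6,10-dimethylundeca-3,5,10-trien-2-one, via (2E,5R)-5-silyloxy-3,7-dimethylocta-2,7-dienal 10 (not isolated)
Conditions: MnO2 (15 equiv), CH2Cl2, rt; filtration; 9 (1.3 equiv), toluene, 60 °C
Reagents that add atoms: none
Why: MnO2 oxidises only the allylic alcohol and the stabilised ylide then gives the E enone (Wittig reaction, as in the homologation of citral to pseudoionone), while the 5E geometry set in step 4 is carried through.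

**Step 6**
Reactants: 11 (3E,5E,8R)-8-{[tert-butyl(diphenyl)silyl]oxy}-6,10-dimethylundeca-3,5,10-trien-2-one
Product: 12 (3E)-4-[(1R,4R)-4-{[tert-butyl(diphenyl)silyl]oxy}-2,6,6-trimethylcyclohex-2-en-1-yl]but-3-en-2-one
Conditions: ClSO3H (2 equiv), 2-nitropropane, −78 °C, short contact; Et3N then aq NaHCO3 at −78 °C
Reagents that add atoms: none
Why: Proposed new method: protonation of the isopropenyl CH2 should give the tertiary C1' cation, C6' of the trisubstituted alkene attacks it to form C1'–C6', and the resulting tertiary C5' cation loses H4' to give C4'=C5'; the closest known reaction is the protic-acid cyclisation of pseudoionone to α-ionone, here with an oxygen on the tether and a 1,1-disubstituted initiator. The ε ring closes in a 6-endo-trig cation–olefin mode through a chair. C6' is set by that chair: the C3' silyloxy group sits equatorial because an axial one would clash with the axial C1' methyl group, and the E geometry of the attacking alkene places the enone arm (trans to the tether) equatorial, so the two groups end 1,4-trans and 3'R is relayed to 6'R. The step needs kinetic loss of H4' rather than H6' or a methyl proton, survival of the C3'–O bond and of the silyl group, and retention of the 5E geometry until the bond is formed. The isopropenyl initiator keeps the oxygen homoallylic to every cation before ring closure, the bulky weakly basic silyl ether resists protonation, and −78 °C with a cold amine quench limits reprotonation to the conjugated β isomer, ionisation of the new allylic ether and E/Z exchange in the protonated dienone. About two equivalents of acid are used because the dienone carbonyl is the most basic site and takes up the first.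

**Step 7**
Reactants: 12 (3E)-4-[(1R,4R)-4-{[tert-butyl(diphenyl)silyl]oxy}-2,6,6-trimethylcyclohex-2-en-1-yl]but-3-en-2-one
Product: 13 (1E)-1-[(1R,4R)-4-{[tert-butyl(diphenyl)silyl]oxy}-2,6,6-trimethylcyclohex-2-en-1-yl]-3-methylpenta-1,4-dien-3-ol (both C3 epimers)
Conditions: CH2=CHMgBr (1.5 equiv), THF, −78 → 0 °C; aq NH4Cl
Reagents that add atoms: vinylmagnesium bromide, C=C[Mg]Br
Why: 1,2-Addition of a vinyl Grignard reagent to the methyl enone, as in the preparation of vinyl-ionols, with the new carbinol centre formed as both epimers and erased in step 8.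

**Step 8**
Reactants: 13 (1E)-1-[(1R,4R)-4-{[tert-butyl(diphenyl)silyl]oxy}-2,6,6-trimethylcyclohex-2-en-1-yl]-3-methylpenta-1,4-dien-3-ol
Product: 14 [(2E,4E)-5-[(1R,4R)-4-{[tert-butyl(diphenyl)silyl]oxy}-2,6,6-trimethylcyclohex-2-en-1-yl]-3-methylpenta-2,4-dien-1-yl]triphenylphosphonium bromide
Conditions: PPh3·HBr (1.05 equiv), CH2Cl2, 0 °C → rt; trituration with EtOAc
Reagents that add atoms: triphenylphosphine hydrobromide, [Br-].[PH+](c1ccccc1)(c1ccccc1)c1ccccc1
Why: The phosphine hydrobromide ionises the tertiary doubly allylic alcohol and the phosphine captures the pentadienyl cation at its primary terminus (SN1' allylic transposition, the standard C15 Wittig-salt synthesis), and one equivalent of this mild acid in CH2Cl2 should leave the secondary silyl ether and H6' untouched.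

**Step 9**
Reactants: 15 ketoisophorone (2,6,6-trimethylcyclohex-2-ene-1,4-dione)
Product: 16 (6R)-2,2,6-trimethylcyclohexane-1,4-dione
Conditions: ene-reductase OYE2, NADP+ (cat.), glucose dehydrogenase, D-glucose, KH2PO4/K2HPO4 buffer (pH 7), 30 °C
Reagents that add atoms: none
Why: Enzymatic conjugate reduction of the enedione C=C by a flavin ene-reductase of the old-yellow-enzyme type is an established route to (6R)-levodione, the enzyme pocket fixing the face of hydride and proton delivery.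

**Step 10**
Reactants: 16 (6R)-2,2,6-trimethylcyclohexane-1,4-dione
Product: 17 (4R,6R)-4-hydroxy-2,2,6-trimethylcyclohexan-1-one
Conditions: LiBH(s-Bu)3 (1.1 equiv), THF, −78 °C; aq NH4Cl
Reagents that add atoms: none
Why: Bulky-hydride ketone reduction in which the reagent attacks the unhindered C4 carbonyl from the equatorial direction, the axial path being blocked by the syn-axial C2 methyl group, to give the axial 4R alcohol trans to the C6 methyl group while the doubly flanked C1 carbonyl does not react.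

**Step 11**
Reactants: 17 (4R,6R)-4-hydroxy-2,2,6-trimethylcyclohexan-1-one
Product: 18 (4R,6R)-4-{[tert-butyl(dimethyl)silyl]oxy}-2,2,6-trimethylcyclohexan-1-one
Conditions: TBSCl, imidazole, DMF, rt → 40 °C
Reagents that add atoms: tert-butyl(chloro)dimethylsilane, CC(C)(C)[Si](C)(C)Cl
Why: Standard silylation of a secondary alcohol, needed before the strong-base and Grignard steps.

**Step 12**
Reactants: 18 (4R,6R)-4-{[tert-butyl(dimethyl)silyl]oxy}-2,2,6-trimethylcyclohexan-1-one
Product: 20 (4R)-4-{[tert-butyl(dimethyl)silyl]oxy}-2,6,6-trimethylcyclohex-1-en-1-yl trifluoromethanesulfonate, via lithium enolate 19 (not isolated)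
Conditions: LiN(i-Pr)2 (1.2 equiv), THF, −78 → 0 °C; PhNTf2 (1.2 equiv), 0 °C → rt
Reagents that add atoms: N-phenylbis(trifluoromethanesulfonimide), O=S(=O)(N(c1ccccc1)S(=O)(=O)C(F)(F)F)C(F)(F)F
Why: The ketone can enolise only toward C6, so a single tetrasubstituted enolate forms and is O-sulfonylated (enol triflate formation), which erases the C6 centre that is no longer needed.

**Step 13**
Reactants: 20 (4R)-4-{[tert-butyl(dimethyl)silyl]oxy}-2,6,6-trimethylcyclohex-1-en-1-yl trifluoromethanesulfonate; 21 but-3-en-2-one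
Product: 22 (3E)-4-[(4R)-4-{[tert-butyl(dimethyl)silyl]oxy}-2,6,6-trimethylcyclohex-1-en-1-yl]but-3-en-2-one
Conditions: 21 (3 equiv), Pd(OAc)2 (5 mol %), PPh3 (10 mol %), Et3N (2 equiv), DMF, 70 °C
Reagents that add atoms: none
Why: Heck reaction of an alkenyl triflate with an electron-poor alkene (oxidative addition to zerovalent palladium, syn-insertion, syn-β-hydride elimination) gives the E dienone, a known way from cyclohexenyl triflates to β-ionones.

**Step 14**
Reactants: 22 (3E)-4-[(4R)-4-{[tert-butyl(dimethyl)silyl]oxy}-2,6,6-trimethylcyclohex-1-en-1-yl]but-3-en-2-one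
Product: 23 (1E)-1-[(4R)-4-{[tert-butyl(dimethyl)silyl]oxy}-2,6,6-trimethylcyclohex-1-en-1-yl]-3-methylpenta-1,4-dien-3-ol (both C3 epimers)
Conditions: CH2=CHMgBr (1.5 equiv), THF, −78 → 0 °C; aq NH4Cl
Reagents that add atoms: vinylmagnesium bromide, C=C[Mg]Br
Why: 1,2-Addition of a vinyl Grignard reagent to the hindered methyl dienone, the classical preparation of a vinyl-β-ionol.

**Step 15**
Reactants: 23 (1E)-1-[(4R)-4-{[tert-butyl(dimethyl)silyl]oxy}-2,6,6-trimethylcyclohex-1-en-1-yl]-3-methylpenta-1,4-dien-3-ol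
Product: 24 [(2E,4E)-5-[(4R)-4-{[tert-butyl(dimethyl)silyl]oxy}-2,6,6-trimethylcyclohex-1-en-1-yl]-3-methylpenta-2,4-dien-1-yl]triphenylphosphonium bromide
Conditions: PPh3·HBr (1.05 equiv), CH2Cl2, 0 °C → rt; trituration with EtOAc
Reagents that add atoms: triphenylphosphine hydrobromide, [Br-].[PH+](c1ccccc1)(c1ccccc1)c1ccccc1
Why: Ionisation of the tertiary doubly allylic alcohol and capture of the polyenyl cation by phosphine at the primary terminus (SN1' allylic transposition), the standard entry to β-C15 Wittig salts.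

**Step 16**
Reactants: 14 ε-C15 phosphonium bromide; 25 (2E,4E,6E)-2,7-dimethylocta-2,4,6-trienedial
Product: 27 (2E,4E,6E,8E,10E,12E)-13-[(1R,4R)-4-{[tert-butyl(diphenyl)silyl]oxy}-2,6,6-trimethylcyclohex-2-en-1-yl]-2,7,11-trimethyltrideca-2,4,6,8,10,12-hexaenal, via ε-C15 ylide 26 (not isolated)
Conditions: 25 (2.5 equiv), NaOMe (1.05 equiv) added slowly, CH2Cl2/MeOH, 0 °C → rt; then heptane, reflux, dark; chromatography with recovery of 25
Reagents that add atoms: none
Why: Wittig reaction of the semi-stabilised allylic ylide with an excess of the symmetrical dialdehyde should stop at mono-olefination (the usual C15 + C10 carotenoid coupling), and the hindered Z isomer at the new bond reverts to E on heating.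

**Step 17**
Reactants: 27 C25 aldehyde; 24 β-C15 phosphonium bromide
Product: 29 all-E (3R,3'R,6'R)-3-O-[tert-butyl(dimethyl)silyl]-3'-O-[tert-butyl(diphenyl)silyl]lutein, via β-C15 ylide 28 (not isolated)
Conditions: 24 (1.2 equiv), NaOMe (1.3 equiv), CH2Cl2/MeOH, 0 °C → rt; then heptane, reflux, dark, Ar
Reagents that add atoms: none
Why: The second Wittig reaction (C15 + C25) completes the C40 polyene, both silyl ethers and the C6' centre being inert to methoxide at room temperature, and the hindered 11Z isomer is isomerised thermally to all-E.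

**Step 18**
Reactants: 29 all-E bis-silyl lutein
Product: 30 all-E (3R,3'R,6'R)-β,ε-carotene-3,3'-diol (lutein)
Conditions: Bu4NF (6 equiv), AcOH (6 equiv), THF, rt → 40 °C, dark
Reagents that add atoms: none
Why: Fluoride cleavage of both silyl ethers, buffered with AcOH to avoid strong base and run without mineral acid because the allylic C3' carbinol of lutein ionises readily.

**Step 19**
Reactants: 30 lutein; 31 hexadecanoyl chloride
Product: 32 helenien, all-E (3R,3'R,6'R)-lutein dipalmitate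
Conditions: 31 (2.5 equiv), pyridine, DMAP (cat.), CH2Cl2, 0 °C → rt, dark; crystallisation
Reagents that add atoms: none
Why: Acylation of both secondary alcohols by the acid chloride under pyridine/DMAP catalysis (nucleophilic acyl substitution) touches no stereocentre, and the basic medium protects the allylic ester from ionisation.

**Compound list**

1 | (R)-epichlorohydrin | ClC[C@H]1CO1 | starting material
2 | (2R)-1-chloro-4-methylpent-4-en-2-ol | ClC[C@H](O)CC(C)=C | intermediate
3 | (2R)-2-(2-methylprop-2-en-1-yl)oxirane | C=C(C)C[C@@H]1CO1 | intermediate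
4 | (4R)-6-methylhept-6-en-1-yn-4-ol | C#CC[C@H](O)CC(C)=C | intermediate
5 | tert-butyl{[(4R)-6-methylhept-6-en-1-yn-4-yl]oxy}diphenylsilane | C#CC[C@H](O[Si](c1ccccc1)(c1ccccc1)C(C)(C)C)CC(C)=C | intermediate
6 | dimethyl[(1E,4R)-4-{[tert-butyl(diphenyl)silyl]oxy}-2,6-dimethylhepta-1,6-dien-1-yl]alane | C[Al](C)/C=C(C)/C[C@H](O[Si](c1ccccc1)(c1ccccc1)C(C)(C)C)CC(C)=C | intermediate
7 | lithium butyl[(1E,4R)-4-{[tert-butyl(diphenyl)silyl]oxy}-2,6-dimethylhepta-1,6-dien-1-yl]dimethylalanate | [Li+].CCCC[Al-](C)(C)/C=C(C)/C[C@H](O[Si](c1ccccc1)(c1ccccc1)C(C)(C)C)CC(C)=C | intermediate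
8 | (2E,5R)-5-{[tert-butyl(diphenyl)silyl]oxy}-3,7-dimethylocta-2,7-dien-1-ol | OC/C=C(C)/C[C@H](O[Si](c1ccccc1)(c1ccccc1)C(C)(C)C)CC(C)=C | intermediate
9 | 1-(triphenylphosphoranylidene)propan-2-one | CC(=O)C=P(c1ccccc1)(c1ccccc1)c1ccccc1 | starting material
10 | (2E,5R)-5-{[tert-butyl(diphenyl)silyl]oxy}-3,7-dimethylocta-2,7-dienal | O=C/C=C(C)/C[C@H](O[Si](c1ccccc1)(c1ccccc1)C(C)(C)C)CC(C)=C | intermediate
11 | (3E,5E,8R)-8-{[tert-butyl(diphenyl)silyl]oxy}-6,10-dimethylundeca-3,5,10-trien-2-one | CC(=O)/C=C/C=C(C)/C[C@H](O[Si](c1ccccc1)(c1ccccc1)C(C)(C)C)CC(C)=C | intermediate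
12 | (3E)-4-[(1R,4R)-4-{[tert-butyl(diphenyl)silyl]oxy}-2,6,6-trimethylcyclohex-2-en-1-yl]but-3-en-2-one | CC(=O)/C=C/[C@H]1C(C)=C[C@H](O[Si](c2ccccc2)(c2ccccc2)C(C)(C)C)CC1(C)C | intermediate
13 | (1E)-1-[(1R,4R)-4-{[tert-butyl(diphenyl)silyl]oxy}-2,6,6-trimethylcyclohex-2-en-1-yl]-3-methylpenta-1,4-dien-3-ol, both C3 epimers | C=CC(C)(O)/C=C/[C@H]1C(C)=C[C@H](O[Si](c2ccccc2)(c2ccccc2)C(C)(C)C)CC1(C)C | intermediate
14 | [(2E,4E)-5-[(1R,4R)-4-{[tert-butyl(diphenyl)silyl]oxy}-2,6,6-trimethylcyclohex-2-en-1-yl]-3-methylpenta-2,4-dien-1-yl]triphenylphosphonium bromide | [Br-].C(/C=C(C)/C=C/[C@H]1C(C)=C[C@H](O[Si](c2ccccc2)(c2ccccc2)C(C)(C)C)CC1(C)C)[P+](c3ccccc3)(c3ccccc3)c3ccccc3 | intermediate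
15 | ketoisophorone, 2,6,6-trimethylcyclohex-2-ene-1,4-dione | CC1=CC(=O)CC(C)(C)C1=O | starting material
16 | (6R)-2,2,6-trimethylcyclohexane-1,4-dione | O=C1C[C@@H](C)C(=O)C(C)(C)C1 | intermediate
17 | (4R,6R)-4-hydroxy-2,2,6-trimethylcyclohexan-1-one | O[C@@H]1C[C@@H](C)C(=O)C(C)(C)C1 | intermediate
18 | (4R,6R)-4-{[tert-butyl(dimethyl)silyl]oxy}-2,2,6-trimethylcyclohexan-1-one | CC(C)(C)[Si](C)(C)O[C@@H]1C[C@@H](C)C(=O)C(C)(C)C1 | intermediate
19 | lithium (4R)-4-{[tert-butyl(dimethyl)silyl]oxy}-2,6,6-trimethylcyclohex-1-en-1-olate | CC1=C(O[Li])C(C)(C)C[C@H](O[Si](C)(C)C(C)(C)C)C1 | intermediate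
20 | (4R)-4-{[tert-butyl(dimethyl)silyl]oxy}-2,6,6-trimethylcyclohex-1-en-1-yl trifluoromethanesulfonate | CC1=C(OS(=O)(=O)C(F)(F)F)C(C)(C)C[C@H](O[Si](C)(C)C(C)(C)C)C1 | intermediate
21 | but-3-en-2-one | CC(=O)C=C | starting material
22 | (3E)-4-[(4R)-4-{[tert-butyl(dimethyl)silyl]oxy}-2,6,6-trimethylcyclohex-1-en-1-yl]but-3-en-2-one | CC1=C(/C=C/C(C)=O)C(C)(C)C[C@H](O[Si](C)(C)C(C)(C)C)C1 | intermediate
23 | (1E)-1-[(4R)-4-{[tert-butyl(dimethyl)silyl]oxy}-2,6,6-trimethylcyclohex-1-en-1-yl]-3-methylpenta-1,4-dien-3-ol, both C3 epimers | CC1=C(/C=C/C(C)(O)C=C)C(C)(C)C[C@H](O[Si](C)(C)C(C)(C)C)C1 | intermediate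
24 | [(2E,4E)-5-[(4R)-4-{[tert-butyl(dimethyl)silyl]oxy}-2,6,6-trimethylcyclohex-1-en-1-yl]-3-methylpenta-2,4-dien-1-yl]triphenylphosphonium bromide | [Br-].CC1=C(/C=C/C(C)=C/C[P+](c2ccccc2)(c2ccccc2)c2ccccc2)C(C)(C)C[C@H](O[Si](C)(C)C(C)(C)C)C1 | intermediate
25 | (2E,4E,6E)-2,7-dimethylocta-2,4,6-trienedial | O=C/C(C)=C/C=C/C=C(C)/C=O | starting material
26 | ylide of 14, triphenyl[(2E,4E)-5-[(1R,4R)-4-{[tert-butyl(diphenyl)silyl]oxy}-2,6,6-trimethylcyclohex-2-en-1-yl]-3-methylpenta-2,4-dien-1-ylidene]phosphorane | [CH-](/C=C(C)/C=C/[C@H]1C(C)=C[C@H](O[Si](c2ccccc2)(c2ccccc2)C(C)(C)C)CC1(C)C)[P+](c3ccccc3)(c3ccccc3)c3ccccc3 | intermediate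
27 | (2E,4E,6E,8E,10E,12E)-13-[(1R,4R)-4-{[tert-butyl(diphenyl)silyl]oxy}-2,6,6-trimethylcyclohex-2-en-1-yl]-2,7,11-trimethyltrideca-2,4,6,8,10,12-hexaenal | O=C/C(C)=C/C=C/C=C(C)/C=C/C=C(C)/C=C/[C@H]1C(C)=C[C@H](O[Si](c2ccccc2)(c2ccccc2)C(C)(C)C)CC1(C)C | intermediate
28 | ylide of 24, triphenyl[(2E,4E)-5-[(4R)-4-{[tert-butyl(dimethyl)silyl]oxy}-2,6,6-trimethylcyclohex-1-en-1-yl]-3-methylpenta-2,4-dien-1-ylidene]phosphorane | CC1=C(/C=C/C(C)=C/[CH-][P+](c2ccccc2)(c2ccccc2)c2ccccc2)C(C)(C)C[C@H](O[Si](C)(C)C(C)(C)C)C1 | intermediate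
29 | all-E (3R,3'R,6'R)-3-O-[tert-butyl(dimethyl)silyl]-3'-O-[tert-butyl(diphenyl)silyl]lutein | CC1=C(/C=C/C(C)=C/C=C/C(C)=C/C=C/C=C(C)/C=C/C=C(C)/C=C/[C@H]2C(C)=C[C@H](O[Si](c3ccccc3)(c3ccccc3)C(C)(C)C)CC2(C)C)C(C)(C)C[C@H](O[Si](C)(C)C(C)(C)C)C1 | intermediate
30 | all-E (3R,3'R,6'R)-β,ε-carotene-3,3'-diol (lutein) | CC1=C(/C=C/C(C)=C/C=C/C(C)=C/C=C/C=C(C)/C=C/C=C(C)/C=C/[C@H]2C(C)=C[C@H](O)CC2(C)C)C(C)(C)C[C@H](O)C1 | intermediate
31 | hexadecanoyl chloride | CCCCCCCCCCCCCCCC(=O)Cl | starting material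
32 | helenien, all-E (3R,3'R,6'R)-lutein dipalmitate | CCCCCCCCCCCCCCCC(=O)O[C@@H]1CC(C)=C(/C=C/C(C)=C/C=C/C(C)=C/C=C/C=C(C)/C=C/C=C(C)/C=C/[C@H]2C(C)=C[C@H](OC(=O)CCCCCCCCCCCCCCC)CC2(C)C)C(C)(C)C1 | target

**Step count**

Total step count: 19. Longest linear sequence: 12 steps (steps 1–8 and 16–19, from (R)-epichlorohydrin); the β branch (steps 9–15) joins at step 17.

**Steps most likely to fail**

Step 6. The cationic closure may be diverted by ionisation of the allylic C3'–O bond once the ring alkene exists, by loss of the silyl group, by migration of the ring alkene into conjugation (loss of H6'), by isomerisation of the isopropenyl group before closure, or by poor 1,4-induction. The fallback takes the ε ring from ketoisophorone instead of closing it and uses only known reaction types. It sets out from ketoisophorone 15.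
- Corey–Bakshi–Shibata reduction of the unhindered C4 carbonyl ((S)-Me-CBS oxazaborolidine, catecholborane, toluene, −78 °C) should give (4R)-4-hydroxy-2,6,6-trimethylcyclohex-2-en-1-one F1. The catalyst enantiomer is the one the usual model predicts with the alkene flank as the large group; this is to be confirmed by Mosher analysis.
- Silylation (TBDPSCl, imidazole, DMF) gives (4R)-4-{[tert-butyl(diphenyl)silyl]oxy}-2,6,6-trimethylcyclohex-2-en-1-one F2.
- Corey–Chaykovsky methylenation of the hindered enone carbonyl (Me3S+ I−, n-BuLi, THF, −10 °C) gives (6R)-6-{[tert-butyl(diphenyl)silyl]oxy}-4,8,8-trimethyl-1-oxaspiro[2.5]oct-4-ene F3.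
- Meinwald rearrangement (MgBr2·OEt2, Et2O, −20 °C) gives (4R)-4-{[tert-butyl(diphenyl)silyl]oxy}-2,6,6-trimethylcyclohex-2-ene-1-carbaldehyde F4 as both C1 epimers.
- Wittig reaction of F4 with 9 (toluene, 60 °C) and chromatographic removal of the 1,4-cis isomer comes back to the route at 12.

Step 8. The acid needed to ionise the tertiary alcohol may also ionise the ring allylic silyl ether or draw H6' into a retro-type double-bond shift, and the new trisubstituted alkene may form as an E/Z mixture. The fallback avoids any cation and sets out from 12.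
- Horner–Wadsworth–Emmons olefination (triethyl phosphonoacetate, NaH, THF, 0 °C → rt) gives ethyl (2E,4E)-5-[(1R,4R)-4-{[tert-butyl(diphenyl)silyl]oxy}-2,6,6-trimethylcyclohex-2-en-1-yl]-3-methylpenta-2,4-dienoate F5, purified from its 2Z isomer.
- Reduction with i-Bu2AlH (toluene, −78 °C) gives (2E,4E)-5-[(1R,4R)-4-{[tert-butyl(diphenyl)silyl]oxy}-2,6,6-trimethylcyclohex-2-en-1-yl]-3-methylpenta-2,4-dien-1-ol F6.
- Appel bromination (CBr4, PPh3, CH2Cl2, −20 °C) gives (2E,4E)-5-[(1R,4R)-4-{[tert-butyl(diphenyl)silyl]oxy}-2,6,6-trimethylcyclohex-2-en-1-yl]-3-methylpenta-2,4-dien-1-yl bromide F7.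
- Quaternisation of F7 with PPh3 (EtOAc, rt) comes back to the route at 14, bypassing 13.

Step 16. The ylide may olefinate both formyl groups of the symmetrical dialdehyde, and its long lifetime in methoxide may allow base-induced migration of the ring double bond. The fallback desymmetrises the C10 unit first and sets out from 25.
- Partial acetalisation (HC(OMe)3, MeOH, pyridinium p-toluenesulfonate cat., rt, chromatography) gives (2E,4E,6E)-8,8-dimethoxy-2,7-dimethylocta-2,4,6-trienal F8.
- Wittig reaction of F8 with one equivalent of 14 (NaOMe, CH2Cl2/MeOH, 0 °C) gives (2E,4E,6E,8E,10E,12E)-1,1-dimethoxy-2,7,11-trimethyl-13-[(1R,4R)-4-{[tert-butyl(diphenyl)silyl]oxy}-2,6,6-trimethylcyclohex-2-en-1-yl]trideca-2,4,6,8,10,12-hexaene F9.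
- Hydrolysis of the conjugated acetal with aqueous oxalic acid (THF, 0 °C) comes back to the route at 27.

**Further compounds**

F1 | step 6 | (4R)-4-hydroxy-2,6,6-trimethylcyclohex-2-en-1-one | CC1=C[C@H](O)CC(C)(C)C1=O
F2 | step 6 | (4R)-4-{[tert-butyl(diphenyl)silyl]oxy}-2,6,6-trimethylcyclohex-2-en-1-one | CC1=C[C@H](O[Si](c2ccccc2)(c2ccccc2)C(C)(C)C)CC(C)(C)C1=O
F3 | step 6 | (6R)-6-{[tert-butyl(diphenyl)silyl]oxy}-4,8,8-trimethyl-1-oxaspiro[2.5]oct-4-ene, both spiro epimers | CC1=C[C@H](O[Si](c2ccccc2)(c2ccccc2)C(C)(C)C)CC(C)(C)C13CO3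
F4 | step 6 | (4R)-4-{[tert-butyl(diphenyl)silyl]oxy}-2,6,6-trimethylcyclohex-2-ene-1-carbaldehyde, both C1 epimers | CC1=C[C@H](O[Si](c2ccccc2)(c2ccccc2)C(C)(C)C)CC(C)(C)C1C=O
F5 | step 8 | ethyl (2E,4E)-5-[(1R,4R)-4-{[tert-butyl(diphenyl)silyl]oxy}-2,6,6-trimethylcyclohex-2-en-1-yl]-3-methylpenta-2,4-dienoate | CCOC(=O)/C=C(C)/C=C/[C@H]1C(C)=C[C@H](O[Si](c2ccccc2)(c2ccccc2)C(C)(C)C)CC1(C)C
F6 | step 8 | (2E,4E)-5-[(1R,4R)-4-{[tert-butyl(diphenyl)silyl]oxy}-2,6,6-trimethylcyclohex-2-en-1-yl]-3-methylpenta-2,4-dien-1-ol | OC/C=C(C)/C=C/[C@H]1C(C)=C[C@H](O[Si](c2ccccc2)(c2ccccc2)C(C)(C)C)CC1(C)C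
F7 | step 8 | (2E,4E)-5-[(1R,4R)-4-{[tert-butyl(diphenyl)silyl]oxy}-2,6,6-trimethylcyclohex-2-en-1-yl]-3-methylpenta-2,4-dien-1-yl bromide | BrC/C=C(C)/C=C/[C@H]1C(C)=C[C@H](O[Si](c2ccccc2)(c2ccccc2)C(C)(C)C)CC1(C)C
F8 | step 16 | (2E,4E,6E)-8,8-dimethoxy-2,7-dimethylocta-2,4,6-trienal | O=C/C(C)=C/C=C/C=C(C)/C(OC)OC
F9 | step 16 | (2E,4E,6E,8E,10E,12E)-1,1-dimethoxy-2,7,11-trimethyl-13-[(1R,4R)-4-{[tert-butyl(diphenyl)silyl]oxy}-2,6,6-trimethylcyclohex-2-en-1-yl]trideca-2,4,6,8,10,12-hexaene | COC(OC)/C(C)=C/C=C/C=C(C)/C=C/C=C(C)/C=C/[C@H]1C(C)=C[C@H](O[Si](c2ccccc2)(c2ccccc2)C(C)(C)C)CC1(C)C
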